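**Assumption:** the target SMILES carries no stereodescriptor and the molecule has no stereocentre; the N1–C3' axis is not assigned, so no stereocontrol is needed and the route delivers the constitution as drawn.

**Retrosynthetic overview**
- Rivularin A comes from threefold electrophilic bromination (C2 and C3 of ring A, C2' of ring B) of a tribromo 1,3'-biindole.
- Key disconnection is C2'–C3' of ring B: an α-(indol-1-yl)benzyl carbanion (a reversed-polarity α-amino carbon, normally an iminium-type acceptor) closes onto an ortho isocyanide carbon (a formyl-level acceptor).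
- The N1–CH2 bond is made in the same flask by SN2 of 5-bromoindolide on an ortho-(chloromethyl)aryl isocyanide.
- That isocyanide comes from lateral lithiation/chlorination of 3,4-dibromo-2-methylphenyl isocyanide, made by carbylamine reaction after para-bromination of 3-bromo-2-methylaniline.
- Ring order: both benzene rings and the ring A pyrrole are bought; the ring B pyrrole is the only ring built, in the key step.

**Step 1**
Reactants: 1 3-bromo-2-methylaniline
Product: 2 3,4-dibromo-2-methylaniline
Conditions: NBS (1.0 equiv), MeCN, 0 °C → rt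
Reagents that add atoms: N-bromosuccinimide, O=C1CCC(=O)N1Br
Why: Electrophilic aromatic bromination in which the NH2 group directs para (C4, also ortho to the existing bromine), and one equivalent of NBS at 0 °C stops at monobromination.

**Step 2**
Reactants: 2 3,4-dibromo-2-methylaniline
Product: 3 1,2-dibromo-4-isocyano-3-methylbenzene
Conditions: CHCl3 (2 equiv), 50% aq NaOH, BnEt3NCl (5 mol %), CH2Cl2, 40 °C
Reagents that add atoms: chloroform, ClC(Cl)Cl
Why: Hofmann carbylamine reaction under phase-transfer catalysis, in which dichlorocarbene is trapped by the arylamine and two HCl are lost to give the aryl isocyanide, a conversion routinely run on ortho-substituted anilines and harmless to aryl bromides.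

**Step 3**
Reactants: 3 1,2-dibromo-4-isocyano-3-methylbenzene
Product: 5 1,2-dibromo-3-(chloromethyl)-4-isocyanobenzene, via lithiated isocyanide 4 (not isolated)
Conditions: LiN(iPr)2 (1.1 equiv), THF, –78 °C; then cannulated into C2Cl6 (1.5 equiv), THF, –78 °C
Reagents that add atoms: hexachloroethane, ClC(Cl)(Cl)C(Cl)(Cl)Cl
Why: Lateral (benzylic) lithiation of an ortho-tolyl isocyanide, as in the first stage of the Ito–Saegusa indole synthesis, gives 4, which does not cyclise at –78 °C and is chlorinated by inverse addition to C2Cl6, a standard Cl+ donor for benzylic organolithiums; the amide base does not exchange the aryl bromides.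

**Step 4**
Reactants: 5 1,2-dibromo-3-(chloromethyl)-4-isocyanobenzene; 6 5-bromo-1H-indole
Product: 11 5-bromo-1-(4,5-dibromo-1H-indol-3-yl)-1H-indole, via sodium 5-bromoindol-1-ide 7 (not isolated), via N-benzylated isocyanide 8 (not isolated), via α-indolyl benzyllithium 9 (not isolated), via 2-lithio-3H-indole 10 (not isolated)
Conditions: 6, NaH (1.0 equiv), THF–DMPU (10:1), 0 °C; 5, 0 °C → rt; then LiN(iPr)2 (2.2 equiv), –78 °C → rt; aq NH4Cl
Reagents that add atoms: none
Why: Proposed new method: indolide 7 displaces the benzylic chloride of 5 (SN2, N-selective in THF–DMPU) to give 8, whose CH2 is acidified by the isocyanoarene, the indole nitrogen and two ring bromines and is removed by LiN(iPr)2 in preference to any ring C–H; the resulting α-amino carbanion 9 uses a carbon that normally reacts as an iminium-type acceptor as a donor and closes 5-endo-dig onto the isocyanide carbon to give imidoyllithium 10, which aromatises by proton shift on quench; the closest known reaction type is the Ito–Saegusa indole synthesis (anionic cyclisation of lithiated ortho-alkylphenyl isocyanides, which tolerates substituents on the benzylic carbon), and no stereocentre survives.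

**Step 5**
Reactants: 11 5-bromo-1-(4,5-dibromo-1H-indol-3-yl)-1H-indole
Product: 12 Rivularin A
Conditions: NBS (3.1 equiv), THF, –78 °C → rt, dark
Reagents that add atoms: N-bromosuccinimide, O=C1CCC(=O)N1Br
Why: Electrophilic bromination of the three remaining pyrrole-ring positions (C3 then C2 of N-substituted ring A, C2' of 3-substituted ring B by the 3-bromoindolenine pathway), which are far more nucleophilic than the bromine-deactivated benzo rings; no stereocentre is formed.

**Compound list**
1 | 3-bromo-2-methylaniline | Cc1c(N)cccc1Br | starting material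
2 | 3,4-dibromo-2-methylaniline | Cc1c(N)ccc(Br)c1Br | intermediate
3 | 1,2-dibromo-4-isocyano-3-methylbenzene (3,4-dibromo-2-methylphenyl isocyanide) | Cc1c([N+]#[C-])ccc(Br)c1Br | intermediate
4 | (2,3-dibromo-6-isocyanophenyl)methyllithium | [Li]Cc1c([N+]#[C-])ccc(Br)c1Br | intermediate (not isolated)
5 | 1,2-dibromo-3-(chloromethyl)-4-isocyanobenzene | ClCc1c([N+]#[C-])ccc(Br)c1Br | intermediate
6 | 5-bromo-1H-indole | Brc1ccc2[nH]ccc2c1 | starting material
7 | sodium 5-bromoindol-1-ide | [Na+].Brc1ccc2[n-]ccc2c1 | intermediate (not isolated)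
8 | 5-bromo-1-[(2,3-dibromo-6-isocyanophenyl)methyl]-1H-indole | Brc1ccc2c(c1)ccn2Cc1c([N+]#[C-])ccc(Br)c1Br | intermediate (not isolated)
9 | [(5-bromo-1H-indol-1-yl)(2,3-dibromo-6-isocyanophenyl)methyl]lithium (configurationally labile carbanion) | [Li]C(n1ccc2cc(Br)ccc12)c1c([N+]#[C-])ccc(Br)c1Br | intermediate (not isolated)
10 | [4,5-dibromo-3-(5-bromo-1H-indol-1-yl)-3H-indol-2-yl]lithium (racemic at C3; centre lost on aromatisation) | [Li]C1=Nc2ccc(Br)c(Br)c2C1n1ccc2cc(Br)ccc12 | intermediate (not isolated)
11 | 5-bromo-1-(4,5-dibromo-1H-indol-3-yl)-1H-indole (4',5,5'-tribromo-1'H-1,3'-biindole) | Brc1ccc2c(c1)ccn2-c1c[nH]c2ccc(Br)c(Br)c12 | intermediate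
12 | Rivularin A (2,2',3,4',5,5'-hexabromo-1'H-1,3'-biindole) | Brc1ccc2c(c1)c(Br)c(Br)n2-c1c(Br)[nH]c2ccc(Br)c(Br)c12 | target

**Total step count:** 5
**Longest linear sequence:** 5 (1 → 2 → 3 → 5 → 11 → 12; 6 enters at step 4)

**Three steps most likely to fail**

Step 4 (one-flask N-alkylation and anionic ring closure). The risk is ring metalation or aryne chemistry from excess LiN(iPr)2 on warming, or a sluggish 5-endo closure of the stabilised carbanion. The fallback sets out from 2 (with 6) and comes back at 11. It keeps the same C2'–C3' construction but uses a nitro-activated benzylic carbon and mild base (Leimgruber–Batcho indole synthesis). Aniline 2 is oxidised (NaBO3·4H2O, AcOH, 55 °C) to 1,2-dibromo-3-methyl-4-nitrobenzene F1. Radical bromination (NBS, AIBN, PhCF3, reflux) gives 1,2-dibromo-3-(bromomethyl)-4-nitrobenzene F2. This alkylates 6 (NaH, DMF, 0 °C) to give 5-bromo-1-[(2,3-dibromo-6-nitrophenyl)methyl]-1H-indole F3. Condensation with tert-butoxybis(dimethylamino)methane (DMF, 110 °C) gives the enamine (E)-2-(5-bromo-1H-indol-1-yl)-2-(2,3-dibromo-6-nitrophenyl)-N,N-dimethylethen-1-amine F4 (geometry inconsequential). Reduction with Fe powder in AcOH/EtOH at 80 °C then closes ring B with loss of dimethylamine to give 11.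

Step 3 (lateral lithiation and chlorination). The risk is Wurtz-type coupling or further deprotonation of the more acidic product 5. The fallback sets out from 2 (with 6) and comes back at 8. It makes the benzylic C–N bond before the isocyanide exists. Aniline 2 is taken as above to 1,2-dibromo-3-methyl-4-nitrobenzene F1, then 1,2-dibromo-3-(bromomethyl)-4-nitrobenzene F2, then 5-bromo-1-[(2,3-dibromo-6-nitrophenyl)methyl]-1H-indole F3. The nitro group is reduced (Fe powder, NH4Cl, EtOH/H2O, 80 °C) to 3,4-dibromo-2-[(5-bromo-1H-indol-1-yl)methyl]aniline F5. N-Formylation (HCO2H/Ac2O, 0 °C) gives N-{3,4-dibromo-2-[(5-bromo-1H-indol-1-yl)methyl]phenyl}formamide F6. Dehydration (PPh3, I2, Et3N, CH2Cl2, 0 °C) gives 8, which is cyclised with LiN(iPr)2 as in the second stage of step 4.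

Step 5 (threefold bromination). The risk is that the third equivalent attacks a benzo position or the nitrogen of ring B instead of C2 of ring A. The fallback sets out from 6 (with 5) and comes back at 12. It installs the ring A bromines before the union. Indole 6 is dibrominated (NBS, 2.1 equiv, THF, –78 °C → rt, used promptly) to 2,3,5-tribromo-1H-indole F7. Its sodium salt is alkylated with 5 to 2,3,5-tribromo-1-[(2,3-dibromo-6-isocyanophenyl)methyl]-1H-indole F8 (not isolated). Cyclisation with LiN(iPr)2 as in step 4 gives 2,3,5-tribromo-1-(4,5-dibromo-1H-indol-3-yl)-1H-indole F9. A single NBS bromination (1.05 equiv, THF, 0 °C) at C2' then gives 12.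

**Further compounds**
F1 | step 4 | 1,2-dibromo-3-methyl-4-nitrobenzene | Cc1c(ccc(Br)c1Br)[N+](=O)[O-]
F2 | step 4 | 1,2-dibromo-3-(bromomethyl)-4-nitrobenzene | BrCc1c(ccc(Br)c1Br)[N+](=O)[O-]
F3 | step 4 | 5-bromo-1-[(2,3-dibromo-6-nitrophenyl)methyl]-1H-indole | Brc1ccc2c(c1)ccn2Cc1c(ccc(Br)c1Br)[N+](=O)[O-]
F4 | step 4 | (E)-2-(5-bromo-1H-indol-1-yl)-2-(2,3-dibromo-6-nitrophenyl)-N,N-dimethylethen-1-amine | CN(C)/C=C(/n1ccc2cc(Br)ccc12)c1c(ccc(Br)c1Br)[N+](=O)[O-]
F5 | step 3 | 3,4-dibromo-2-[(5-bromo-1H-indol-1-yl)methyl]aniline | Nc1ccc(Br)c(Br)c1Cn1ccc2cc(Br)ccc12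
F6 | step 3 | N-{3,4-dibromo-2-[(5-bromo-1H-indol-1-yl)methyl]phenyl}formamide | O=CNc1ccc(Br)c(Br)c1Cn1ccc2cc(Br)ccc12
F7 | step 5 | 2,3,5-tribromo-1H-indole | Brc1ccc2[nH]c(Br)c(Br)c2c1
F8 | step 5 | 2,3,5-tribromo-1-[(2,3-dibromo-6-isocyanophenyl)methyl]-1H-indole | Brc1ccc2c(c1)c(Br)c(Br)n2Cc1c([N+]#[C-])ccc(Br)c1Br
F9 | step 5 | 2,3,5-tribromo-1-(4,5-dibromo-1H-indol-3-yl)-1H-indole | Brc1ccc2c(c1)c(Br)c(Br)n2-c1c[nH]c2ccc(Br)c(Br)c12
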